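**Retrosynthetic overview**

1. Side-chain C–C bond first, with reversed polarity: aldehyde 1 + formaldehyde 2, through the acyl-anion (Breslow) form 3 of 1, gives α-hydroxy ketone 4; C=O to CH2 gives arylethanol 5 (ring A with its side chain).
2. Ring B electrophile: vanillin 6 ⇒ 5,6-dibromovanillin 7 ⇒ benzylic alcohol 8.
3. ArCH2–Ar bond: Friedel–Crafts benzylation of 5 by 8, para to the unflanked OMe of 5 ⇒ diarylmethane 9.
4. End game: O-demethylation ⇒ pentaol 10; selective O-sulfation of the one aliphatic OH ⇒ target 11.
5. No ring is built: both benzene rings are bought (in 1 and 6) and only substituted.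

Assumption: the target has no stereocentre (it is achiral), so no stereocontrol is needed; it is isolated as the free hydrogen sulfate as drawn.

**Route**

Step 1
Reactants: 1 3-bromo-4,5-dimethoxybenzaldehyde; 2 formaldehyde (charged as paraformaldehyde)
Product: 4 1-(3-bromo-4,5-dimethoxyphenyl)-2-hydroxyethan-1-one, via Breslow intermediate 3 (not isolated)
Conditions: 2 as (CH2O)n (3 equiv), 3-mesityl-4,5-dimethylthiazolium perchlorate (10 mol %), iPr2NEt (20 mol %), THF, 60 °C
Reagents that add atoms: none
Why: NHC-catalysed cross-acyloin (benzoin-type) hydroxymethylation, in which the carbene turns the aldehyde carbon of 1 into a nucleophilic acyl anion equivalent (3) that adds to formaldehyde, the more electrophilic and non-enolisable partner, so two carbonyl carbons are joined with no by-product and no stereocentre.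

Step 2
Reactants: 4 1-(3-bromo-4,5-dimethoxyphenyl)-2-hydroxyethan-1-one
Product: 5 2-(3-bromo-4,5-dimethoxyphenyl)ethan-1-ol
Conditions: Et3SiH (4 equiv), TFA, TfOH (10 mol %), 0 → 45 °C; aq. NaHCO3/MeOH work-up
Reagents that add atoms: none
Why: Ionic hydrogenation (Kursanov–Parnes reduction) of an aryl ketone to CH2 via two protonation/hydride-transfer events at the benzylic carbon, the same reagent pair that turns chloroacetyl arenes into 2-chloroethyl arenes; a 1,2-H shift to the arylacetaldehyde would converge on the same product, ArBr and OMe are inert, and any O-trifluoroacetate is cleaved in the work-up.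

Step 3
Reactants: 6 vanillin (4-hydroxy-3-methoxybenzaldehyde)
Product: 7 2,3-dibromo-4-hydroxy-5-methoxybenzaldehyde (5,6-dibromovanillin)
Conditions: Br2 (2.3 equiv), Fe powder (5 mol %), AcOH, rt → 50 °C
Reagents that add atoms: bromine, BrBr
Why: Electrophilic aromatic bromination, first ortho to the free OH (C5) and then para to the OMe (C6), the established way to 5,6-dibromovanillin; the aldehyde is not touched.

Step 4
Reactants: 7 2,3-dibromo-4-hydroxy-5-methoxybenzaldehyde
Product: 8 2,3-dibromo-4-(hydroxymethyl)-6-methoxyphenol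
Conditions: NaBH4 (1.5 equiv), THF–MeOH, 0 °C; aqueous work-up
Reagents that add atoms: none
Why: Borohydride reduction of the aldehyde to the benzylic alcohol; aryl bromides and the phenol survive.

Step 5
Reactants: 5 2-(3-bromo-4,5-dimethoxyphenyl)ethan-1-ol; 8 2,3-dibromo-4-(hydroxymethyl)-6-methoxyphenol
Product: 9 2-{3-bromo-2-[(2,3-dibromo-4-hydroxy-5-methoxyphenyl)methyl]-4,5-dimethoxyphenyl}ethan-1-ol
Conditions: 5 (2 equiv, excess recovered), 8 added slowly, TfOH (10 mol %), HFIP, 0 °C → rt
Reagents that add atoms: none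
Why: Friedel–Crafts benzylation in which 8 ionises to a para-hydroxybenzyl (quinone-methide-like) cation that attacks 5 at C2, para to the unflanked 5-OMe and next to Br (the same site preference as the second bromination of 5-bromovanillin), while O-benzylation of the alcohol is reversible under the acid and excess 5 suppresses self-condensation of 8.

Step 6
Reactants: 9 2-{3-bromo-2-[(2,3-dibromo-4-hydroxy-5-methoxyphenyl)methyl]-4,5-dimethoxyphenyl}ethan-1-ol
Product: 10 3-bromo-4-[(2,3-dibromo-4,5-dihydroxyphenyl)methyl]-5-(2-hydroxyethyl)benzene-1,2-diol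
Conditions: BBr3 (8 equiv), CH2Cl2, −78 → 0 °C, 4 h; MeOH then H2O
Reagents that add atoms: none
Why: BBr3 aryl methyl ether cleavage (Lewis acid–base adduct, then SN2 of bromide on the methyl group) at all three OMe groups, kept at or below 0 °C so the primary alcohol stays as its borate ester (hydrolysed on work-up) and does not go on to the alkyl bromide; ArBr and the diarylmethane are stable.

Step 7
Reactants: 10 3-bromo-4-[(2,3-dibromo-4,5-dihydroxyphenyl)methyl]-5-(2-hydroxyethyl)benzene-1,2-diol
Product: 11 2-{3-bromo-2-[(2,3-dibromo-4,5-dihydroxyphenyl)methyl]-4,5-dihydroxyphenyl}ethyl hydrogen sulfate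
Conditions: SO3·pyridine (1.2 equiv), DMF, 0 °C, 2 h; H2O; C18 (H2O–MeCN); Dowex 50W-X8 (H+), lyophilise cold
Reagents that add atoms: sulfur trioxide–pyridine complex, [O-]S(=O)(=O)[n+]1ccccc1
Why: O-sulfation with an SO3–amine complex under neutral conditions, where the unhindered primary aliphatic OH is much more nucleophilic than the non-ionised, H-bonded, bromine-flanked catechol OH groups (the same order as Ser/Thr over Tyr), so about one equivalent should give the alkyl monosulfate.

**Compound list**

1 | 3-bromo-4,5-dimethoxybenzaldehyde (5-bromoveratraldehyde) | COc1cc(C=O)cc(Br)c1OC | starting material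
2 | formaldehyde (used as paraformaldehyde) | C=O | starting material
3 | Breslow intermediate: 2-[(3-bromo-4,5-dimethoxyphenyl)(hydroxy)methylidene]-3-mesityl-4,5-dimethyl-2,3-dihydro-1,3-thiazole | OC(c1cc(Br)c(OC)c(OC)c1)=C1SC(C)=C(C)N1c1c(C)cc(C)cc1C | intermediate
4 | 1-(3-bromo-4,5-dimethoxyphenyl)-2-hydroxyethan-1-one | COc1cc(C(=O)CO)cc(Br)c1OC | intermediate
5 | 2-(3-bromo-4,5-dimethoxyphenyl)ethan-1-ol | COc1cc(CCO)cc(Br)c1OC | intermediate
6 | vanillin (4-hydroxy-3-methoxybenzaldehyde) | COc1cc(C=O)ccc1O | starting material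
7 | 2,3-dibromo-4-hydroxy-5-methoxybenzaldehyde | COc1cc(C=O)c(Br)c(Br)c1O | intermediate
8 | 2,3-dibromo-4-(hydroxymethyl)-6-methoxyphenol | COc1cc(CO)c(Br)c(Br)c1O | intermediate
9 | 2-{3-bromo-2-[(2,3-dibromo-4-hydroxy-5-methoxyphenyl)methyl]-4,5-dimethoxyphenyl}ethan-1-ol | OCCc1cc(OC)c(OC)c(Br)c1Cc1cc(OC)c(O)c(Br)c1Br | intermediate
10 | 3-bromo-4-[(2,3-dibromo-4,5-dihydroxyphenyl)methyl]-5-(2-hydroxyethyl)benzene-1,2-diol | OCCc1cc(O)c(O)c(Br)c1Cc1cc(O)c(O)c(Br)c1Br | intermediate
11 | 2-{3-bromo-2-[(2,3-dibromo-4,5-dihydroxyphenyl)methyl]-4,5-dihydroxyphenyl}ethyl hydrogen sulfate | O=S(=O)(O)OCCc1cc(O)c(O)c(Br)c1Cc1cc(O)c(O)c(Br)c1Br | target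

**Totals**

Total steps: 7. Longest linear sequence: 5 steps (steps 1, 2, 5, 6, 7; the ring-B branch, steps 3, 4, 5, 6, 7, is equally long).

**Three steps most likely to fail, with fallbacks**

Step 5. The benzyl cation could attack C6 of 5 instead of C2, 8 could self-condense, or the benzyl ether of 5 could persist. The fallback sets out from 5 and aldehyde 7 (step 4 is then left out) and comes back at 9. Oxa-Pictet–Spengler condensation of 5 with 7 (TfOH, CH2Cl2–HFIP, rt) closes the oxocarbenium ion onto ring A and gives racemic 8-bromo-1-(2,3-dibromo-4-hydroxy-5-methoxyphenyl)-6,7-dimethoxyisochromane F1. The aldehyde cannot self-alkylate and the tether makes the C–C bond intramolecularly ortho to the side chain. Et3SiH/TFA then ionises the doubly benzylic C1–O bond, and hydride capture opens the ring to 9. This does not help if the fault is attack at C6, because the tether allows both ortho positions.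

Step 6. The free primary alcohol may be converted into the alkyl bromide before all three ethers are cleaved. The fallback sets out from 9 and comes back at 10. Ac2O/pyridine gives 2-{2-[(4-acetoxy-2,3-dibromo-5-methoxyphenyl)methyl]-3-bromo-4,5-dimethoxyphenyl}ethyl acetate F2. The ester-capped oxygen no longer forms an alkoxyborane, so BBr3 can be run to completion (−78 °C → rt). The MeOH quench is then warmed to 40 °C, and the HBr/MeOH formed transesterifies both acetates to give 10.

Step 7. Over- or mis-sulfation at the phenols is possible, and the product is acid-labile. The fallback sets out from 10 and comes back at 11. PhB(OH)2 (2.1 equiv, 4 Å MS, THF–pyridine) ties up both catechols as the cyclic bis(phenylboronate) of 10 F3 and leaves only the primary OH free. SO3·pyridine then gives the bis(phenylboronate) ethyl hydrogen sulfate F4. Mild aqueous work-up (pH 5, Et2O wash to remove the boronic acid) hydrolyses the boronates to 11.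

**Further compounds**

F1 | step 5 | 8-bromo-1-(2,3-dibromo-4-hydroxy-5-methoxyphenyl)-6,7-dimethoxyisochromane (racemic) | COc1cc2CCOC(c3cc(OC)c(O)c(Br)c3Br)c2c(Br)c1OC
F2 | step 6 | 2-{2-[(4-acetoxy-2,3-dibromo-5-methoxyphenyl)methyl]-3-bromo-4,5-dimethoxyphenyl}ethyl acetate | CC(=O)OCCc1cc(OC)c(OC)c(Br)c1Cc1cc(OC)c(OC(C)=O)c(Br)c1Br
F3 | step 7 | bis(phenylboronate) of 10 (both catechols as 2-phenyl-1,3,2-benzodioxaboroles, primary OH free) | OCCc1cc2OB(c3ccccc3)Oc2c(Br)c1Cc1cc2OB(c3ccccc3)Oc2c(Br)c1Br
F4 | step 7 | bis(phenylboronate) of 11 (O-sulfate of F3) | O=S(=O)(O)OCCc1cc2OB(c3ccccc3)Oc2c(Br)c1Cc1cc2OB(c3ccccc3)Oc2c(Br)c1Br
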